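Start with a subtraction: take the last product reading of a run from each charge, as if each unit of product had used one of starting material and one of partner. Product divided by the two remainders multiplied together gives 0.00527 mM⁻¹ for the elm run at 18 h. This is the charge quotient. At one temperature, a stall that is an equilibrium keeps this quotient whatever the recipe, so turning each setting is a test.

| setting | elm | birch | oak | larch | ash |
|---|---|---|---|---|---|
| starting material | 150 mM | 150 mM | 300 mM | 150 mM | 150 mM |
| partner | 150 mM | 150 mM | 150 mM | 75.0 mM | 150 mM |
| catalyst | 3.00 mM | 1.50 mM | 3.00 mM | 3.00 mM | 3.00 mM |
| time |  |  |  |  | 72 h |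

- elm run (time / h: [product] / mM): 0.72: 3.2; 1.4: 6.7; 2.6: 13.3; 5.0: 27.6; 9.5: 43.2; 18: 51.3
- birch run (time / h: [product] / mM): 0.72: 1.7; 1.4: 3.2; 2.6: 7.4; 5.0: 15.5; 9.5: 28.8; 18: 36.9
- oak run (time / h: [product] / mM): 0.72: 4.2; 1.4: 9.6; 2.6: 23.8; 5.0: 54.4; 9.5: 76.4; 18: 78.5
- larch run (time / h: [product] / mM): 0.72: 2.0; 1.4: 3.7; 2.6: 5.8; 5.0: 10.1; 9.5: 15.9; 18: 20.5

(readings scatter by 0.4 mM)

* the power of [starting material] that the first rate follows, about the charge of the elm run; measure it at two percent of starting material made into product (one fixed amount of product, the same in the runs compared)
* the power of [catalyst] that the first rate follows, about the charge of the elm run; measure it at two percent of starting material made into product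
* product in the ash run at 72 h, as a share of the starting material charged

- Overall: starting material + partner -> product, with catalyst as catalyst.
- Constant volume, constant temperature.
- Readings of a species count what is bound in complexes too.
- An order is taken over about fifteen percent of the charge, up and down.

Take the catalyst first. By hand, half the catalyst leaves an equilibrium quotient alone and stretches the clock about twice. The first readings of elm and birch give a rough order in catalyst of 0.913. Yet the birch run at 18 h stands at 36.9 mM, less than the elm run at 9.5 h with 43.2 mM, so the stretched clock does not quite hold late on.

Next the starting material. Twice the charge should push product up at a constant quotient, and the oak run gives 0.00496 mM⁻¹, against 0.00527 mM⁻¹ in the elm run. The first oak reading, set against the first elm reading, gives a rough order in starting material of 0.392.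

Last the partner. At half the charge, partner is the limiting reagent in the larch run, and the quotient should hold again. It reads 0.00290 mM⁻¹, lower than in elm or oak, although the mean larch rate between the last two readings is down to 0.541 mM h⁻¹.

So I treat the elm stall as a fading rate, not a balance. Over its last two intervals, the mean rate read from the elm run falls from 3.47 mM h⁻¹ to 0.953 mM h⁻¹, a fade of 0.199 h⁻¹. If that fade goes on, I estimate a tail of 2.06 mM, so the ash run, which has elm's charges, should end near 35.6%.

The forecast gives 0.4, 0.9 and 36%, and its grounds differ from mine, since it reads the stalls as “an equilibrium with K about 0.005 per mM”.

The flask gives 0.37, 0.82 and 34.7%.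

    catalyst + starting material ⇌ catalyst-substrate complex, settled at all times (41.80 M⁻¹)
    catalyst-substrate complex + partner ⇌ ternary complex, settled at all times (1.550 M⁻¹)
    ternary complex → product + catalyst (7.956 h⁻¹)
    starting material + partner + product → 2 product (20.09 M⁻² h⁻¹)
    partner → lost reagent (0.1393 h⁻¹)

The ash run has elm's charges, so a level read from the elm run carries over whatever stops the ash run, and the ash charge quotient comes to 0.00541 mM⁻¹. What stops it is the conversion of partner into lost reagent. The same ash flask without that step proves it, with product at 97.2% of the starting material at 72 h, and there the charge quotient climbs to 8.13 mM⁻¹.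

The runs stem from a simulated flask with made-up constants; scatter was added.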